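**Plan**

- Numbering: ring atoms as in cyclohexanone 13 (C-1 carbonyl, C-2 and C-4 methyl-bearing methines, C-3 quaternary); side chain C-1' (CH2 on the quinone) to C-5' (CH2 on the ring).
- Cuts: hydroxyquinone ← resorcinol; carbinol C-4'–alkenyl C-3' bond ← keto aldehyde 14 + aryl-bearing (E)-alkenyl iodide 22; CH2–CHO ← ethynyl; cyclohexanone ← acyclic alkynyl epoxy-olefin 11, by cutting ring bond C-2–C-3 and returning the ethynyl carbon from C-3 to C-2.
- Enabling feature: the row O=C-1, C-2(H)(Me), C-3(Me)(side chain), C-4(H)(Me) can be read as an epoxide (C-1/C-2) and a trisubstituted alkene (C-3/C-4). One cation, formed at C-4 on ring closure, is then handed on to C-3, C-2 and C-1 by 1,2-shifts of H, the side-chain carbon and H, and ends as the carbonyl.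
- Forward: Claisen and Still–Gennari steps build the (Z,E)-dienol; Sharpless epoxidation and Ohira–Bestmann homologation give 11; step 7 closes the cyclohexanone (the only ring closed in the route, the arene is bought); then alkyne hydration, Ni/Cr union with 22, phenol release and oxidation to the quinone.
- Stereochemistry: the epoxide centres (L-(+)-tartrate) and the Z and E alkene geometries are translated by a chair transition state and three anti 1,2-shifts into C-2, C-3 and C-4 (side chain cis to both flanking methyls); the carbinol comes from a chiral chromium catalyst; the side-chain E-alkene from syn-hydrozirconation.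

Key step: step 7

Remark on the chemistry: racemic 1 is used, because its only stereocentre is lost in step 1.

**Step 1**
Reactants: 1 3-methylbut-3-en-2-ol (racemic); 2 ethyl vinyl ether
Product: 4 (4E)-4-methylhex-4-enal, via allyl vinyl ether 3 (not isolated)
Conditions: Hg(OAc)2 (cat.), 2 as solvent, reflux; then 130 °C, sealed tube
Reagents that add atoms: none
Why: Transvinylation followed by Claisen rearrangement through a chair with the carbinol methyl equatorial should give the (E)-trisubstituted alkene, and the only stereocentre of 1 is destroyed, so none has to be set.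

**Step 2**
Reactants: 4 (4E)-4-methylhex-4-enal; 5 methyl 2-[bis(2,2,2-trifluoroethoxy)phosphoryl]propanoate
Product: 6 methyl (2Z,6E)-2,6-dimethylocta-2,6-dienoate
Conditions: KN(SiMe3)2, 18-crown-6, THF, −78 °C
Reagents that add atoms: none
Why: Still–Gennari olefination, in which the electron-poor phosphonate eliminates quickly from the kinetic adduct, should give the (Z)-enoate with the ester cis to the chain, the geometry that later places the migrating carbon axial; no stereocentre is formed.

**Step 3**
Reactants: 6 methyl (2Z,6E)-2,6-dimethylocta-2,6-dienoate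
Product: 7 (2Z,6E)-2,6-dimethylocta-2,6-dien-1-ol
Conditions: i-Bu2AlH (2.2 equiv), CH2Cl2, −78 to 0 °C; aq. potassium sodium tartrate
Reagents that add atoms: none
Why: 1,2-Reduction of the enoate by the aluminium hydride should give the allylic alcohol without change of either alkene geometry; no stereocentre is formed.

**Step 4**
Reactants: 7 (2Z,6E)-2,6-dimethylocta-2,6-dien-1-ol
Product: 8 [(2S,3R)-2-methyl-3-[(3E)-3-methylpent-3-en-1-yl]oxiran-2-yl]methanol
Conditions: Ti(OiPr)4 (cat.), L-(+)-diethyl tartrate (cat.), t-BuOOH, 4 Å molecular sieves, CH2Cl2, −20 °C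
Reagents that add atoms: tert-butyl hydroperoxide, CC(C)(C)OO
Why: Sharpless asymmetric epoxidation, in which the titanium tartrate bound to the allylic hydroxyl oxidizes only the allylic alkene and, with the L-(+)-ligand, attacks the face that makes the CH2OH-bearing carbon S, so that the Z geometry fixes the pair as (2S,3R) under reagent control.

**Step 5**
Reactants: 8 [(2S,3R)-2-methyl-3-[(3E)-3-methylpent-3-en-1-yl]oxiran-2-yl]methanol
Product: 9 (2R,3R)-2-methyl-3-[(3E)-3-methylpent-3-en-1-yl]oxirane-2-carbaldehyde
Conditions: PhI(OAc)2, TEMPO (cat.), CH2Cl2, rt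
Reagents that add atoms: none
Why: Oxoammonium-mediated oxidation of the primary alcohol should stop at the aldehyde, which has no α-hydrogen and cannot epimerize (the new descriptor at C-2 reflects only a change of priorities).

**Step 6**
Reactants: 9 (2R,3R)-2-methyl-3-[(3E)-3-methylpent-3-en-1-yl]oxirane-2-carbaldehyde; 10 dimethyl (1-diazo-2-oxopropyl)phosphonate
Product: 11 (2S,3R)-2-ethynyl-2-methyl-3-[(3E)-3-methylpent-3-en-1-yl]oxirane
Conditions: K2CO3, MeOH, 0 °C to rt
Reagents that add atoms: none
Why: Ohira–Bestmann (Seyferth–Gilbert) homologation through the alkylidene carbene should convert the aldehyde into the terminal alkyne under mild base and leave the epoxide and its two stereocentres untouched.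

**Step 7**
Reactants: 11 (2S,3R)-2-ethynyl-2-methyl-3-[(3E)-3-methylpent-3-en-1-yl]oxirane
Product: 13 (2S,3S,4S)-3-ethynyl-2,3,4-trimethylcyclohexan-1-one, via cyclohexyl cation 12 (not isolated)
Conditions: MeAlCl2 (1.5 equiv), CH2Cl2, −78 to −40 °C; then aq. HCl
Reagents that add atoms: none
Why: Proposed new method: Coordination of MeAlCl2 to the epoxide oxygen should ionize the tertiary propargylic C–O bond while the trisubstituted alkene attacks this carbon from the back through a chair (6-endo-tet at the epoxide, 6-endo-trig at the alkene), giving tertiary cation 12, which is then relayed by three suprafacial, antiperiplanar 1,2-shifts (axial H to the cationic carbon, axial ethynyl from the former epoxide carbon, axial H from the carbinol carbon) until it is quenched as the aluminium-bound ketone. The closest known reaction types are the Lewis-acid epoxide-initiated cation–olefin cyclization and the stereospecific 1,2-hydride and 1,2-carbon shift relays of tertiary cyclohexyl cations (friedo-type and semipinacol rearrangements), the same relay that the presumed biosynthesis of this trimethylcyclohexanone unit uses with a migrating methyl; new is its use in a monocycle with an sp carbon as the migrating group. C-4 is set by the (E)-alkene, which places its hydrogen axial so that it migrates and leaves the methyl on the other face; the quaternary C-3 is set because the ethynyl group, cis to the chain on the epoxide (Z geometry of step 2) and therefore axial, enters anti to the departing hydride and so ends cis to both flanking methyls; C-2 receives its hydride anti to the departing ethynyl, which is also the thermodynamically preferred epimer; the absolute sense of all three comes from the epoxide of step 4. The step needs the relay to outrun proton loss, capture of the cation by chloride or by the ring oxygen, and plain rearrangement of the epoxide to an open-chain ketone. This is helped by the non-basic medium at low temperature, by the equatorial aluminium-bound oxygen that cannot reach the cation without a boat, by a terminal alkyne that is too poor a π-nucleophile to trap the cation, and by the fact that only the last shift, to the carbonyl, is irreversible, so that alkenes or chlorides formed on the way can re-enter the cation manifold. Methyl migration should not compete, because only the axial ethynyl bond is antiperiplanar to the empty orbital at C-3.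

**Step 8**
Reactants: 13 (2S,3S,4S)-3-ethynyl-2,3,4-trimethylcyclohexan-1-one
Product: 14 2-[(1S,2S,6S)-1,2,6-trimethyl-3-oxocyclohexyl]acetaldehyde
Conditions: [CpRu(MeCN)3]PF6 (cat.), 5,5'-bis(trifluoromethyl)-2,2'-bipyridine (cat.), N-methylpyrrolidin-2-one/H2O, 25 °C
Reagents that add atoms: water, O
Why: Ruthenium-catalysed anti-Markovnikov hydration through a vinylidene complex should place the oxygen on the terminal carbon and give the aldehyde, while the ketone and the three ring stereocentres are left alone.

**Step 9**
Reactants: 15 orcinol (5-methylbenzene-1,3-diol)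
Product: 16 4-chloro-5-methylbenzene-1,3-diol
Conditions: SO2Cl2 (1.0 equiv), Et2O, 0 °C
Reagents that add atoms: sulfuryl chloride, ClS(Cl)(=O)=O
Why: Electrophilic aromatic chlorination should go to C-4, which is para to one hydroxyl and ortho to the other and less crowded than C-2 between the two hydroxyls; no stereocentre is involved.

**Step 10**
Reactants: 16 4-chloro-5-methylbenzene-1,3-diol
Product: 17 1-chloro-2,4-bis(methoxymethoxy)-6-methylbenzene
Conditions: MeOCH2Cl, i-Pr2NEt, CH2Cl2, 0 °C to rt
Reagents that add atoms: chloromethyl methyl ether, COCCl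
Why: O-Alkylation of both phenols should give acetal ethers that direct the metalation of step 11 and survive the organometallic steps; no stereocentre is involved.

**Step 11**
Reactants: 17 1-chloro-2,4-bis(methoxymethoxy)-6-methylbenzene; 18 1-bromobut-2-yne
Product: 20 3-(but-2-yn-1-yl)-1-chloro-2,4-bis(methoxymethoxy)-6-methylbenzene, via aryllithium 19 (not isolated)
Conditions: n-BuLi, THF, 0 °C; then 18, −78 °C to rt
Reagents that add atoms: none
Why: Directed ortho-metalation at the position flanked by both acetal ethers, followed by SN2 alkylation of the hard aryllithium by the propargylic bromide (no copper, to avoid SN2' attack to an allene), should give the skipped aryl alkyne; no stereocentre is involved.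

**Step 12**
Reactants: 20 3-(but-2-yn-1-yl)-1-chloro-2,4-bis(methoxymethoxy)-6-methylbenzene
Product: 22 1-chloro-3-[(2E)-3-iodobut-2-en-1-yl]-2,4-bis(methoxymethoxy)-6-methylbenzene, via alkenylzirconocene 21 (not isolated)
Conditions: Cp2Zr(H)Cl (2 equiv), THF, 40 °C; then I2, 0 °C
Reagents that add atoms: iodine, II
Why: Hydrozirconation adds H and Zr syn and, under equilibration with excess reagent, should place zirconium on the alkyne carbon next to the small methyl group, and iodinolysis with retention should then give the (E)-alkenyl iodide; no stereocentre is involved.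

**Step 13**
Reactants: 14 2-[(1S,2S,6S)-1,2,6-trimethyl-3-oxocyclohexyl]acetaldehyde; 22 1-chloro-3-[(2E)-3-iodobut-2-en-1-yl]-2,4-bis(methoxymethoxy)-6-methylbenzene
Product: 23 (2S,3S,4S)-3-[(2S,3E)-5-[3-chloro-2,6-bis(methoxymethoxy)-4-methylphenyl]-2-hydroxy-3-methylpent-3-en-1-yl]-2,3,4-trimethylcyclohexan-1-one
Conditions: CrCl2 (cat.), chiral 2-(oxazolin-2-yl)aryl sulfonamide ligand (cat., the enantiomer that gives the S carbinol), 1,8-bis(dimethylamino)naphthalene (cat.), NiCl2·(2,9-dimethyl-1,10-phenanthroline) (cat.), Mn, Cp2ZrCl2, LiCl, MeCN, rt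
Reagents that add atoms: none
Why: Catalytic asymmetric Nozaki–Hiyama–Kishi coupling, in which the alkenyl group passes from nickel to a chromium centre that carries the chiral ligand and adds to the aldehyde but not to the hindered ring ketone, should set the new carbinol as S under catalyst control (the ring stereocentres are too remote to steer it) with retention of the E geometry.

**Step 14**
Reactants: 23 (2S,3S,4S)-3-[(2S,3E)-5-[3-chloro-2,6-bis(methoxymethoxy)-4-methylphenyl]-2-hydroxy-3-methylpent-3-en-1-yl]-2,3,4-trimethylcyclohexan-1-one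
Product: 24 (2S,3S,4S)-3-[(2S,3E)-5-(3-chloro-2,6-dihydroxy-4-methylphenyl)-2-hydroxy-3-methylpent-3-en-1-yl]-2,3,4-trimethylcyclohexan-1-one
Conditions: Me3SiOTf, 2,2'-bipyridyl, CH2Cl2, 0 °C; then H2O
Reagents that add atoms: none
Why: Silyl triflate/bipyridyl cleavage of the aryl methoxymethyl ethers runs without free protic acid, so the ionizable secondary allylic alcohol (silylated in passing and freed on work-up) and all stereocentres should survive.

**Step 15**
Reactants: 24 (2S,3S,4S)-3-[(2S,3E)-5-(3-chloro-2,6-dihydroxy-4-methylphenyl)-2-hydroxy-3-methylpent-3-en-1-yl]-2,3,4-trimethylcyclohexan-1-one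
Product: 25 5-chloro-2-hydroxy-3-[(2E,4S)-4-hydroxy-3-methyl-5-[(1S,2S,6S)-1,2,6-trimethyl-3-oxocyclohexyl]pent-2-en-1-yl]-6-methylcyclohexa-2,5-diene-1,4-dione
Conditions: (KSO3)2NO, KH2PO4 buffer, acetone/H2O, 0 °C to rt
Reagents that add atoms: potassium nitrosodisulfonate, [O]N(S(=O)(=O)[O-])S(=O)(=O)[O-].[K+].[K+]
Why: Teuber oxidation of the resorcinol at its only free ring position, which is para to one hydroxyl, should give the para-quinone and leave the other hydroxyl as the 2-hydroxy group, while alkene, carbinol and ketone are inert to the nitroxide.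

**Compound list**

1 | 3-methylbut-3-en-2-ol (racemic) | CC(O)C(C)=C | starting material
2 | ethyl vinyl ether | C=COCC | starting material
3 | 3-(ethenyloxy)-2-methylbut-1-ene (racemic) | C=COC(C)C(C)=C | intermediate (not isolated)
4 | (4E)-4-methylhex-4-enal | O=CCC/C(C)=C/C | intermediate
5 | methyl 2-[bis(2,2,2-trifluoroethoxy)phosphoryl]propanoate | COC(=O)C(C)P(=O)(OCC(F)(F)F)OCC(F)(F)F | starting material
6 | methyl (2Z,6E)-2,6-dimethylocta-2,6-dienoate | COC(=O)/C(C)=C\CC/C(C)=C/C | intermediate
7 | (2Z,6E)-2,6-dimethylocta-2,6-dien-1-ol | OC/C(C)=C\CC/C(C)=C/C | intermediate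
8 | [(2S,3R)-2-methyl-3-[(3E)-3-methylpent-3-en-1-yl]oxiran-2-yl]methanol (hydroxymethyl cis to the pentenyl chain) | OC[C@]1(C)O[C@@H]1CC/C(C)=C/C | intermediate
9 | (2R,3R)-2-methyl-3-[(3E)-3-methylpent-3-en-1-yl]oxirane-2-carbaldehyde | O=C[C@]1(C)O[C@@H]1CC/C(C)=C/C | intermediate
10 | dimethyl (1-diazo-2-oxopropyl)phosphonate | CC(=O)C(=[N+]=[N-])P(=O)(OC)OC | starting material
11 | (2S,3R)-2-ethynyl-2-methyl-3-[(3E)-3-methylpent-3-en-1-yl]oxirane (ethynyl cis to the chain) | C#C[C@]1(C)O[C@@H]1CC/C(C)=C/C | intermediate
12 | dichloro(methyl)aluminate of (1R,2R,3S)-2-ethynyl-1-oxido-2,3,4-trimethylcyclohexan-4-ylium (chair; ethynyl axial and anti to H-1 and H-3, aluminium-bound oxygen equatorial) | C#C[C@]1(C)[C@H](O[Al-](C)(Cl)Cl)CC[C+](C)[C@@H]1C | intermediate (not isolated)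
13 | (2S,3S,4S)-3-ethynyl-2,3,4-trimethylcyclohexan-1-one (ethynyl cis to the methyls at C-2 and C-4) | C#C[C@]1(C)[C@H](C)C(=O)CC[C@@H]1C | intermediate
14 | 2-[(1S,2S,6S)-1,2,6-trimethyl-3-oxocyclohexyl]acetaldehyde | O=CC[C@]1(C)[C@H](C)C(=O)CC[C@@H]1C | intermediate
15 | orcinol (5-methylbenzene-1,3-diol) | Cc1cc(O)cc(O)c1 | starting material
16 | 4-chloro-5-methylbenzene-1,3-diol | Cc1cc(O)cc(O)c1Cl | intermediate
17 | 1-chloro-2,4-bis(methoxymethoxy)-6-methylbenzene | Cc1cc(OCOC)cc(OCOC)c1Cl | intermediate
18 | 1-bromobut-2-yne | CC#CCBr | starting material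
19 | [3-chloro-2,6-bis(methoxymethoxy)-4-methylphenyl]lithium | Cc1cc(OCOC)c([Li])c(OCOC)c1Cl | intermediate (not isolated)
20 | 3-(but-2-yn-1-yl)-1-chloro-2,4-bis(methoxymethoxy)-6-methylbenzene | Cc1cc(OCOC)c(CC#CC)c(OCOC)c1Cl | intermediate
21 | chlorobis(cyclopentadienyl)[(2E)-4-[3-chloro-2,6-bis(methoxymethoxy)-4-methylphenyl]but-2-en-2-yl]zirconium | Cc1cc(OCOC)c(C/C=C(\C)[Zr](Cl)(C2C=CC=C2)C2C=CC=C2)c(OCOC)c1Cl | intermediate (not isolated)
22 | 1-chloro-3-[(2E)-3-iodobut-2-en-1-yl]-2,4-bis(methoxymethoxy)-6-methylbenzene | Cc1cc(OCOC)c(C/C=C(\C)I)c(OCOC)c1Cl | intermediate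
23 | (2S,3S,4S)-3-[(2S,3E)-5-[3-chloro-2,6-bis(methoxymethoxy)-4-methylphenyl]-2-hydroxy-3-methylpent-3-en-1-yl]-2,3,4-trimethylcyclohexan-1-one | Cc1cc(OCOC)c(C/C=C(\C)[C@@H](O)C[C@]2(C)[C@H](C)C(=O)CC[C@@H]2C)c(OCOC)c1Cl | intermediate
24 | (2S,3S,4S)-3-[(2S,3E)-5-(3-chloro-2,6-dihydroxy-4-methylphenyl)-2-hydroxy-3-methylpent-3-en-1-yl]-2,3,4-trimethylcyclohexan-1-one | Cc1cc(O)c(C/C=C(\C)[C@@H](O)C[C@]2(C)[C@H](C)C(=O)CC[C@@H]2C)c(O)c1Cl | intermediate
25 | 5-chloro-2-hydroxy-3-[(2E,4S)-4-hydroxy-3-methyl-5-[(1S,2S,6S)-1,2,6-trimethyl-3-oxocyclohexyl]pent-2-en-1-yl]-6-methylcyclohexa-2,5-diene-1,4-dione | CC1=C(Cl)C(=O)C(C/C=C(\C)[C@@H](O)C[C@]2(C)[C@H](C)C(=O)CC[C@@H]2C)=C(O)C1=O | target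

**Totals**

Total step count: 15.
Longest linear sequence: 11 steps (steps 1 to 8, then 13 to 15).

**Steps most likely to fail**

Step 7 (the labelled step). The cation may lose a proton or be captured by chloride or by the ring oxygen before the relay is complete, or the epoxide may rearrange to an open-chain ketone without cyclizing. The fallback uses known chemistry and makes the quaternary centre by a sigmatropic transfer on a preformed ring. It sets out from ethyl vinyl ether 2, the only numbered compound it keeps, and comes back at keto aldehyde 14.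
- Commercial 3-ethoxy-2-methylcyclohex-2-en-1-one would be methylated at C-6 (LiN(iPr)2, MeI, THF, −78 °C) to racemic 3-ethoxy-2,6-dimethylcyclohex-2-en-1-one F1.
- Addition of MeLi and aqueous HCl (Stork–Danheiser transposition) would give racemic 2,3,4-trimethylcyclohex-2-en-1-one F2.
- Corey–Bakshi–Shibata reduction with (S)-2-methyl-CBS-oxazaborolidine and BH3·SMe2 should make the carbinol R in both enantiomers of F2. The cis alcohol (1R,4S)-2,3,4-trimethylcyclohex-2-en-1-ol F3 would then be separated by chromatography from the trans alcohol (1R,4R)-2,3,4-trimethylcyclohex-2-en-1-ol F4, which is discarded.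
- Transvinylation of F3 with 2 (Hg(OAc)2 cat.) would give (3R,6S)-3-(ethenyloxy)-1,2,6-trimethylcyclohex-1-ene F5. Claisen rearrangement at about 180 °C should deliver the two-carbon unit to the face of the C–O bond, that is cis to the neighbouring ring methyl, and give 2-[(1S,6S)-1,2,6-trimethylcyclohex-2-en-1-yl]acetaldehyde F6.
- BH3·THF followed by NaOH/H2O2 would reduce the aldehyde and hydroborate the alkene (boron on the less substituted carbon) to (3S,4S)-3-(2-hydroxyethyl)-2,3,4-trimethylcyclohexan-1-ol F7, a mixture at the two new centres.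
- Double oxidation with Dess–Martin periodinane and equilibration of the α-methyl centre (Et3N) would give 14.

Step 8. The bulky alkyne on a quaternary carbon may be slow to form the ruthenium vinylidene, so that it stays unchanged or gives the methyl ketone. The fallback sets out from alkynyl ketone 13 and comes back at 14. Zirconium-catalysed hydroboration with pinacolborane (HBpin, Cp2Zr(H)Cl cat., CH2Cl2), which does not reduce the ketone, would give (2S,3R,4S)-2,3,4-trimethyl-3-[(E)-2-(4,4,5,5-tetramethyl-1,3,2-dioxaborolan-2-yl)ethenyl]cyclohexan-1-one F8. Oxidation with NaBO3·4H2O in THF/H2O would give the enol and hence 14.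

Step 13. Facial selectivity at the new carbinol may be poor, because the ligand must do all the work. The fallback sets out from 14 and 22 and comes back at 23. The coupling is run without chiral ligand (CrCl2 in excess, NiCl2 cat., DMSO) to give 23 mixed with its carbinol epimer (2S,3S,4S)-3-[(2R,3E)-5-[3-chloro-2,6-bis(methoxymethoxy)-4-methylphenyl]-2-hydroxy-3-methylpent-3-en-1-yl]-2,3,4-trimethylcyclohexan-1-one F9. MnO2 in CH2Cl2 should oxidize only the allylic alcohol of both epimers to (2S,3S,4S)-3-[(3E)-5-[3-chloro-2,6-bis(methoxymethoxy)-4-methylphenyl]-3-methyl-2-oxopent-3-en-1-yl]-2,3,4-trimethylcyclohexan-1-one F10. Corey–Bakshi–Shibata reduction with (R)-2-methyl-CBS-oxazaborolidine and catecholborane at −78 °C, where the conjugated ketone is expected to react before the hindered ring ketone, would return 23.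

**Further compounds**

F1 | step 7 | 3-ethoxy-2,6-dimethylcyclohex-2-en-1-one (racemic) | CCOC1=C(C)C(=O)C(C)CC1
F2 | step 7 | 2,3,4-trimethylcyclohex-2-en-1-one (racemic) | CC1CCC(=O)C(C)=C1C
F3 | step 7 | (1R,4S)-2,3,4-trimethylcyclohex-2-en-1-ol | C[C@H]1CC[C@@H](O)C(C)=C1C
F4 | step 7 | (1R,4R)-2,3,4-trimethylcyclohex-2-en-1-ol | C[C@@H]1CC[C@@H](O)C(C)=C1C
F5 | step 7 | (3R,6S)-3-(ethenyloxy)-1,2,6-trimethylcyclohex-1-ene | C[C@H]1CC[C@@H](OC=C)C(C)=C1C
F6 | step 7 | 2-[(1S,6S)-1,2,6-trimethylcyclohex-2-en-1-yl]acetaldehyde | O=CC[C@]1(C)C(C)=CCC[C@@H]1C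
F7 | step 7 | (3S,4S)-3-(2-hydroxyethyl)-2,3,4-trimethylcyclohexan-1-ol (mixture of epimers at C-1 and C-2) | OCC[C@]1(C)C(C)C(O)CC[C@@H]1C
F8 | step 8 | (2S,3R,4S)-2,3,4-trimethyl-3-[(E)-2-(4,4,5,5-tetramethyl-1,3,2-dioxaborolan-2-yl)ethenyl]cyclohexan-1-one | CC1(C)OB(/C=C/[C@]2(C)[C@H](C)C(=O)CC[C@@H]2C)OC1(C)C
F9 | step 13 | (2S,3S,4S)-3-[(2R,3E)-5-[3-chloro-2,6-bis(methoxymethoxy)-4-methylphenyl]-2-hydroxy-3-methylpent-3-en-1-yl]-2,3,4-trimethylcyclohexan-1-one | Cc1cc(OCOC)c(C/C=C(\C)[C@H](O)C[C@]2(C)[C@H](C)C(=O)CC[C@@H]2C)c(OCOC)c1Cl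
F10 | step 13 | (2S,3S,4S)-3-[(3E)-5-[3-chloro-2,6-bis(methoxymethoxy)-4-methylphenyl]-3-methyl-2-oxopent-3-en-1-yl]-2,3,4-trimethylcyclohexan-1-one | Cc1cc(OCOC)c(C/C=C(\C)C(=O)C[C@]2(C)[C@H](C)C(=O)CC[C@@H]2C)c(OCOC)c1Cl
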